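The unprimed coumarin's benzene ring is built rather than bought. Its C6(aryl)–C7(OMe) edge is read as an aryl methoxyacetylene, and C8(H)–C8a(O)–C4a(ester carbon, later C4)–C5(Me) as the diene of a 4-methoxy-6-methyl-2-pyranone-5-carboxylate. One thermal inverse-demand Diels–Alder reaction with loss of CO2 forms C5–C6 and C7–C8 and gives the hexasubstituted ring. The 6,8' bond, made beforehand as an unhindered aryl–alkyne bond, thereby becomes the crowded biaryl bond. The precursors are a push–pull pyranone ester and 2-(methoxyethynyl)-1,3-dimethoxy-5-methylbenzene, a methyl ynol ether that cannot fragment by retro-ene reaction. Both pyranone rings are closed last with ketenylidenetriphenylphosphorane.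

Key step: step 6

Assumption: the target is drawn without an axial descriptor, so the 6,8' biaryl axis is left unspecified and compounds 15 to 19 are made as racemates about that axis.

Step 1
Reactants: 1 dimethyl 3-oxopentanedioate; 2 acetyl chloride
Product: 3 dimethyl 2-acetyl-3-oxopentanedioate
Conditions: MgCl2, pyridine, CH2Cl2, 0 °C to rt; aq. HCl work-up
Reagents that add atoms: none
Why: Soft enolisation with MgCl2 and pyridine gives the chelated magnesium enolate of the β-keto ester, which should undergo Claisen-type C-acylation by acetyl chloride, the chelate suppressing O-acylation and a second acylation.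

Step 2
Reactants: 3 dimethyl 2-acetyl-3-oxopentanedioate
Product: 4 methyl 4-hydroxy-6-methyl-2-oxo-2H-pyran-5-carboxylate
Conditions: conc. H2SO4, 0 °C to rt; ice quench
Reagents that add atoms: none
Why: Acid-promoted enol lactonisation of the 3,5-dioxo ester (the cyclisation that turns triacetic acid esters into 4-hydroxy-2-pyranones) should join the acetyl enol oxygen to the remote ester with loss of methanol, while the ester on the acetylated carbon cannot reach and stays as the C5 carboxylate.

Step 3
Reactants: 4 methyl 4-hydroxy-6-methyl-2-oxo-2H-pyran-5-carboxylate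
Product: 5 methyl 4-methoxy-6-methyl-2-oxo-2H-pyran-5-carboxylate
Conditions: Me2SO4, K2CO3, acetone, reflux
Reagents that add atoms: dimethyl sulfate, COS(=O)(=O)OC
Why: Williamson-type O-alkylation of the acidic vinylogous carboxylic acid with a hard methylating agent should give the 4-methoxy-2-pyranone, as it does for 4-hydroxy-6-methyl-2-pyranone, rather than C3-methylation.

Step 4
Reactants: 6 3,5-dimethoxytoluene
Product: 8 2-iodo-1,3-dimethoxy-5-methylbenzene, via (2,6-dimethoxy-4-methylphenyl)lithium 7 (not isolated)
Conditions: n-BuLi, TMEDA, THF, 0 °C to rt; I2, THF, −78 °C to rt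
Reagents that add atoms: iodine, II
Why: Directed ortho-metalation removes the proton between the two methoxy groups, which both coordinate lithium and acidify that position, and iodinolysis of the aryllithium then gives the iodide.

Step 5
Reactants: 8 2-iodo-1,3-dimethoxy-5-methylbenzene; 9 chloroacetaldehyde dimethyl acetal
Product: 12 2-(methoxyethynyl)-1,3-dimethoxy-5-methylbenzene, via lithium methoxyacetylide 10 (not isolated), via methoxyethynylzinc chloride 11 (not isolated)
Conditions: 9, LiNEt2 (3 equiv), THF, 0 °C; ZnCl2, 0 °C; then 8, Pd(PPh3)4 (5 mol %), THF, 50 °C; pH 8 work-up, Et3N-deactivated silica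
Reagents that add atoms: none
Why: Twofold base-induced elimination from the acetal (methanol, then HCl) gives the lithium acetylide, and after transmetalation to zinc a Negishi coupling (oxidative addition of the aryl iodide to zerovalent palladium, fast alkynyl transfer, reductive elimination) should form the aryl–alkyne bond under non-acidic conditions that spare the ynol ether.

Step 6
Reactants: 5 methyl 4-methoxy-6-methyl-2-oxo-2H-pyran-5-carboxylate; 12 2-(methoxyethynyl)-1,3-dimethoxy-5-methylbenzene
Product: 14 methyl 3-(2,6-dimethoxy-4-methylphenyl)-4,6-dimethoxy-2-methylbenzoate, via bridged lactone cycloadduct 13 (not isolated)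
Conditions: 5 (2 equiv), 12 (1 equiv), toluene (2 M), BHT (5 mol %), 2,6-lutidine (10 mol %), sealed tube, 140 °C
Reagents that add atoms: none
Why: The 2-pyranone, made electron-poor by its lactone carbonyl and C5 ester, should react as the diene C3=C4–C5=C6 with the electron-rich ynol ether in an asynchronous inverse-electron-demand [4+2] cycloaddition to give the 2-oxabicyclo[2.2.2]octadienone 13, which aromatises irreversibly by retro-[4+2] expulsion of CO2. The closest known reaction type is the Diels–Alder/decarboxylation of 2-pyranone carboxylates with ynamines, ketene acetals and 1-alkoxyalkynes to give substituted benzoates. The one new ring, the hexasubstituted benzene ring, is closed by an intermolecular two-bond annulation across pyranone C3 and C6 (C7–C8 and C5–C6 in coumarin numbering), not by cyclisation of a chain. No stereocentre persists, because the two bridgehead centres of 13 vanish with CO2 and the new biaryl axis carries two identical ortho methoxy groups on one ring. The selectivity needed is regiochemical (aryl-bearing alkyne carbon to the methyl-bearing C6) and matched polarity should secure it: the ynol ether is nucleophilic at the carbon remote from oxygen, C6 is the β-carbon of the C5 acrylate ester and vinylogous to the lactone carbonyl, and the 4-methoxy group makes C3 the terminus that captures the oxygen-stabilised cationic carbon. A methyl ynol ether has no β-hydrogen and so cannot collapse to a ketene by retro-ene loss of an alkene at this temperature, while the hindered base and BHT guard it against acid-induced hydration and radical oligomerisation.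

Step 7
Reactants: 14 methyl 3-(2,6-dimethoxy-4-methylphenyl)-4,6-dimethoxy-2-methylbenzoate
Product: 15 methyl 3-(3-iodo-2,6-dimethoxy-4-methylphenyl)-4,6-dimethoxy-2-methylbenzoate
Conditions: NIS (1.0 equiv), TFA (10 mol %), MeCN, 0 °C to rt
Reagents that add atoms: N-iodosuccinimide, O=C1CCC(=O)N1I
Why: Electrophilic aromatic iodination should occur on the dimethoxytolyl ring, whose two equivalent free positions are para to one methoxy group, ortho to the other and to methyl, and carry no acceptor, in preference to the single free position of the benzoate ring, which is wedged between two methoxy groups and deactivated by the ester.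

Step 8
Reactants: 15 methyl 3-(3-iodo-2,6-dimethoxy-4-methylphenyl)-4,6-dimethoxy-2-methylbenzoate
Product: 16 methyl 3-[2,6-dimethoxy-3-(methoxycarbonyl)-4-methylphenyl]-4,6-dimethoxy-2-methylbenzoate
Conditions: Pd(OAc)2 (5 mol %), Xantphos (6 mol %), CO (5 bar), Et3N, MeOH/DMF, 80 °C
Reagents that add atoms: carbon monoxide, [C-]#[O+]; methanol, CO
Why: Palladium-catalysed methoxycarbonylation (oxidative addition of the aryl iodide, CO insertion, methanolysis of the aroylpalladium species) should install the second ester, the iodide and a wide-bite-angle ligand being chosen because the reacting carbon is flanked by methoxy and methyl groups.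

Step 9
Reactants: 16 methyl 3-[2,6-dimethoxy-3-(methoxycarbonyl)-4-methylphenyl]-4,6-dimethoxy-2-methylbenzoate
Product: 17 methyl 6-hydroxy-3-[2-hydroxy-6-methoxy-3-(methoxycarbonyl)-4-methylphenyl]-4-methoxy-2-methylbenzoate
Conditions: BCl3 (3 equiv), CH2Cl2, −78 to 0 °C; H2O
Reagents that add atoms: none
Why: In this chelation-controlled Lewis acid ether cleavage BCl3 binds each ester carbonyl together with the neighbouring methoxy oxygen in a six-membered chelate, so chloride should remove only those two methyl groups and leave the methoxy groups para to the esters and the esters themselves intact.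

Step 10
Reactants: 17 methyl 6-hydroxy-3-[2-hydroxy-6-methoxy-3-(methoxycarbonyl)-4-methylphenyl]-4-methoxy-2-methylbenzoate
Product: 19 4,4',7,7'-tetramethoxy-5,5'-dimethyl-2H,2'H-[6,8'-bichromene]-2,2'-dione, via bis(triphenylphosphoranylideneacetate) ester 18 (not isolated)
Conditions: Ph3P=C=C=O (2.5 equiv), toluene, reflux
Reagents that add atoms: ketenylidenetriphenylphosphorane, O=C=C=P(c1ccccc1)(c1ccccc1)c1ccccc1
Why: Each phenol adds across the ketene C=C bond of the cumulated ylide to give an aryl ester-stabilised phosphorane, which should close the pyranone ring by intramolecular Wittig olefination of the adjacent methyl ester carbonyl, the ester methoxy group becoming the 4-methoxy group, as is known for methyl 2-hydroxy-4-methoxy-6-methylbenzoate.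

Compound list
1 | dimethyl 3-oxopentanedioate | COC(=O)CC(=O)CC(=O)OC | starting material
2 | acetyl chloride | CC(=O)Cl | starting material
3 | dimethyl 2-acetyl-3-oxopentanedioate (drawn as the keto form) | COC(=O)CC(=O)C(C(C)=O)C(=O)OC | intermediate
4 | methyl 4-hydroxy-6-methyl-2-oxo-2H-pyran-5-carboxylate | COC(=O)c1c(C)oc(=O)cc1O | intermediate
5 | methyl 4-methoxy-6-methyl-2-oxo-2H-pyran-5-carboxylate | COC(=O)c1c(C)oc(=O)cc1OC | intermediate
6 | 3,5-dimethoxytoluene | COc1cc(C)cc(OC)c1 | starting material
7 | (2,6-dimethoxy-4-methylphenyl)lithium | [Li]c1c(OC)cc(C)cc1OC | intermediate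
8 | 2-iodo-1,3-dimethoxy-5-methylbenzene | COc1cc(C)cc(OC)c1I | intermediate
9 | chloroacetaldehyde dimethyl acetal | COC(CCl)OC | starting material
10 | lithium methoxyacetylide | [Li]C#COC | intermediate
11 | methoxyethynylzinc chloride | COC#C[Zn]Cl | intermediate
12 | 2-(methoxyethynyl)-1,3-dimethoxy-5-methylbenzene | COC#Cc1c(OC)cc(C)cc1OC | intermediate
13 | methyl 7-(2,6-dimethoxy-4-methylphenyl)-5,8-dimethoxy-1-methyl-3-oxo-2-oxabicyclo[2.2.2]octa-5,7-diene-6-carboxylate (racemic, the two bridgehead configurations tied by the bicycle) | CC12OC(=O)C(C(OC)=C1C(=O)OC)C(OC)=C2c1c(OC)cc(C)cc1OC | intermediate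
14 | methyl 3-(2,6-dimethoxy-4-methylphenyl)-4,6-dimethoxy-2-methylbenzoate | COC(=O)c1c(C)c(-c2c(OC)cc(C)cc2OC)c(OC)cc1OC | intermediate
15 | methyl 3-(3-iodo-2,6-dimethoxy-4-methylphenyl)-4,6-dimethoxy-2-methylbenzoate (racemic axis) | COC(=O)c1c(C)c(-c2c(OC)cc(C)c(I)c2OC)c(OC)cc1OC | intermediate
16 | methyl 3-[2,6-dimethoxy-3-(methoxycarbonyl)-4-methylphenyl]-4,6-dimethoxy-2-methylbenzoate (racemic axis) | COC(=O)c1c(C)c(-c2c(OC)cc(C)c(C(=O)OC)c2OC)c(OC)cc1OC | intermediate
17 | methyl 6-hydroxy-3-[2-hydroxy-6-methoxy-3-(methoxycarbonyl)-4-methylphenyl]-4-methoxy-2-methylbenzoate (racemic axis) | COC(=O)c1c(C)c(-c2c(OC)cc(C)c(C(=O)OC)c2O)c(OC)cc1O | intermediate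
18 | bis[(triphenylphosphoranylidene)acetate] ester of the two phenols of 17 (racemic axis) | COC(=O)c1c(C)c(-c2c(OC)cc(C)c(C(=O)OC)c2OC(=O)C=P(c3ccccc3)(c3ccccc3)c3ccccc3)c(OC)cc1OC(=O)C=P(c4ccccc4)(c4ccccc4)c4ccccc4 | intermediate
19 | 4,4',7,7'-tetramethoxy-5,5'-dimethyl-2H,2'H-[6,8'-bichromene]-2,2'-dione (racemic axis) | COc1cc2oc(=O)cc(OC)c2c(C)c1-c1c(OC)cc(C)c2c(OC)cc(=O)oc12 | target

Total step count: 10. Longest linear sequence: 8 steps (steps 1, 2, 3, 6, 7, 8, 9, 10, from dimethyl 3-oxopentanedioate); the alkyne branch (steps 4 and 5) joins at step 6.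

Steps most likely to fail

1. Step 6. The bond between the aryl-bearing alkyne carbon and the methyl-bearing pyranone carbon may form too slowly at temperatures the ynol ether tolerates. Oligomerisation or hydration of the alkyne could then outrun the cycloaddition, or some of the material could combine in the reverse orientation. The fallback replaces ring construction by a biaryl cross-coupling. It sets out from 6: the aryllithium 7 of step 4 is quenched with B(OMe)3 and hydrolysed to (2,6-dimethoxy-4-methylphenyl)boronic acid F1. Purchased methyl 2,4-dimethoxy-6-methylbenzoate F2 is brominated with NBS in MeCN at the position next to its methyl group to give methyl 3-bromo-4,6-dimethoxy-2-methylbenzoate F3. Suzuki–Miyaura coupling of F1 with F3 (Pd(OAc)2, SPhos, K3PO4, toluene/water, 100 °C) should give 14, where the route is rejoined before step 7.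

2. Step 5. Oxidative addition at the iodide flanked by two methoxy groups may be slow, and the ynol ether may be lost by hydration to an arylacetic ester during coupling, work-up or chromatography. The fallback makes the alkyne by elimination instead of cross-coupling. It sets out from 6: the aryllithium 7 is added to 2-methoxy-N-methoxy-N-methylacetamide (THF, −78 to 0 °C) to give 1-(2,6-dimethoxy-4-methylphenyl)-2-methoxyethan-1-one F4. The chelated lithium enolate (LiN(SiMe3)2, THF, −78 °C) is trapped with PhNTf2 as (Z)-1-(2,6-dimethoxy-4-methylphenyl)-2-methoxyethenyl trifluoromethanesulfonate F5. Anti-elimination of triflate with KOt-Bu (THF, −78 to 0 °C) should give 12, where the route is rejoined before step 6.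

3. Step 8. Oxidative addition and CO insertion at the doubly ortho-substituted carbon may be slower than hydrodeiodination, returning 14. The fallback uses electrophilic formylation and oxidation, with no halide and no palladium. It sets out from 14: Rieche formylation (Cl2CHOMe, TiCl4, CH2Cl2, −78 to 0 °C) at the same electron-rich position should give methyl 3-(3-formyl-2,6-dimethoxy-4-methylphenyl)-4,6-dimethoxy-2-methylbenzoate F6. Pinnick oxidation (NaClO2, NaH2PO4, 2-methyl-2-butene, t-BuOH/water) gives methyl 3-(3-carboxy-2,6-dimethoxy-4-methylphenyl)-4,6-dimethoxy-2-methylbenzoate F7. Methylation (MeI, K2CO3, DMF) gives 16, where the route is rejoined before step 9.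

Further compounds
F1 | step 6 | (2,6-dimethoxy-4-methylphenyl)boronic acid | COc1cc(C)cc(OC)c1B(O)O
F2 | step 6 | methyl 2,4-dimethoxy-6-methylbenzoate (purchased) | COC(=O)c1c(C)cc(OC)cc1OC
F3 | step 6 | methyl 3-bromo-4,6-dimethoxy-2-methylbenzoate | COC(=O)c1c(C)c(Br)c(OC)cc1OC
F4 | step 5 | 1-(2,6-dimethoxy-4-methylphenyl)-2-methoxyethan-1-one | COCC(=O)c1c(OC)cc(C)cc1OC
F5 | step 5 | (Z)-1-(2,6-dimethoxy-4-methylphenyl)-2-methoxyethenyl trifluoromethanesulfonate | CO/C=C(\OS(=O)(=O)C(F)(F)F)c1c(OC)cc(C)cc1OC
F6 | step 8 | methyl 3-(3-formyl-2,6-dimethoxy-4-methylphenyl)-4,6-dimethoxy-2-methylbenzoate | COC(=O)c1c(C)c(-c2c(OC)cc(C)c(C=O)c2OC)c(OC)cc1OC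
F7 | step 8 | methyl 3-(3-carboxy-2,6-dimethoxy-4-methylphenyl)-4,6-dimethoxy-2-methylbenzoate | COC(=O)c1c(C)c(-c2c(OC)cc(C)c(C(=O)O)c2OC)c(OC)cc1OC
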